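**Target's price.** Each target costs one partner, as does each isomer of the product and each quenched reagent. These flasks share one partner charge and differ in substrate.

| setting | violet | green | teal | summer | dusk | dawn | autumn |
|---|---|---|---|---|---|---|---|
| substrate | 0.058 M | 0.44 M | 2.1 M | 0.080 M | 0.25 M | 0.60 M | 2.0 M |
| partner | 0.345 M | 0.345 M | 0.345 M | 0.345 M | 0.345 M | 0.345 M | 0.345 M |
| capture agent | 4.6 mM | 4.6 mM | 4.6 mM | 4.60 mM | 4.60 mM | 4.60 mM | 4.60 mM |
| protic impurity | 4.6 mM | 4.6 mM | 4.6 mM | 4.60 mM | 4.60 mM | 4.60 mM | 4.60 mM |
| remark | run made earlier | run made earlier | run made earlier |  |  |  |  |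
| time |  |  |  | 3.0 h | 3.0 h | 3.0 h | 3.0 h |

- violet (time / min: target / %): 8.00: 1.0; 25.0: 5.8; 40.0: 10.3; 60.0: 16.5; 90.0: 22.6
- green (time / min: target / %): 8.00: 0.8; 15.0: 2.0; 25.0: 4.3; 50.0: 11.1; 90.0: 16.1
- teal (time / min: target / %): 8.00: 0.5; 25.0: 1.6; 40.0: 2.1; 60.0: 2.0; 90.0: 2.8

(standard deviation of a reading: 0.5 percentage points)

- the numbers in the tables scatter by 0.5 percentage points (one standard deviation)
- steps under discussion: substrate + partner -> isomer of the product; partner + protic impurity -> quenched reagent; partner + tautomer -> target; substrate <-> tautomer; capture agent + tautomer -> trapped intermediate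
- "hardly changes" means that all values lie within two and a half points (for a concentration: within two and a half percent of the largest)

- [target] at the end for summer, dusk, dawn, autumn, in this order
- how that number moves from the first to the last of them (rises all the way / falls, then rises / rises, then falls / falls all the way / hardly changes)

**Partner budget.** Subtract the protic impurity from the partner charge, counting one partner per impurity. This leaves 0.340 M, the partner budget, which target and isomer must share.

**Thin extreme.** Put substrate below the budget, as in violet. Partner outlasts the substrate, so target is a share of the substrate and grows with the charge. Violet reads 22.6% at 90.0 min and is still rising, so put summer above 0.0181 M.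

**Thick extreme.** Put substrate far above the budget, as in teal. Partner becomes the limiting reagent, and target and isomer together stop at the budget. Teal's readings from 40.0 min on lie flat within the scatter and average 0.0483 M, which is 14.2% of the budget. Take autumn near that level.

**Between them.** Green's charge lies above the budget, yet green reads 0.0708 M at 90.0 min, above teal's level. So expect a rise, then a fall, with the top near green's charge.

**The flask.** The forecast gives 0.026 M, 0.07 M, 0.092 M and 0.068 M, rises, then falls, with the high charge “limited by the partner lost to the isomer”, and its autumn stands above the teal level reckoned here. The flask gives 0.0224 M, 0.0731 M, 0.0984 M and 0.0438 M, rises, then falls, turning at 0.47 M.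

    substrate + partner → isomer of the product (k = 3.30 M⁻¹ h⁻¹)
    partner + protic impurity → quenched reagent (k = 2100 M⁻¹ h⁻¹)
    partner + tautomer → target (k = 8.30 M⁻¹ h⁻¹)
    substrate ⇌ tautomer (K = 2.40, k = 0.450 h⁻¹)
    capture agent + tautomer → trapped intermediate (k = 3.70 M⁻¹ h⁻¹)

**Budget spent.** Autumn ends with 0% of its partner, and the falling level of partner is the largest single effect on its target. With partner held at its charge, autumn would give 0.528 M rather than 0.0438 M, more than the budget. A tenfold time leaves autumn's target where it stands. Dawn turns 28.9% of the budget into target, and autumn turns 12.9%.

(The numbers in the tables are simulated for an exercise.)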